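A small charge is where I began: the gas offers 5.8 mM of partner against 0.050 M of substrate, and it is held, so I wrote the balance of partner first.

| flask | substrate | gas | temperature | time |
|---|---|---|---|---|
| summer | 0.050 M | 5.8 mM (held) | 50 °C | 80 min |
| autumn | 0.050 M | 5.8 mM (held) | 70 °C | 80 min |

    substrate + partner ⇌ target (K1 = 480 M⁻¹, k1 = 79 M⁻¹ min⁻¹, Ea1 = 46.0 kJ mol⁻¹, ΔH1 = −39.0 kJ mol⁻¹)
    substrate + partner ⇌ isomer of the product A (K2 = 500 M⁻¹, k2 = 4.8 M⁻¹ min⁻¹, Ea2 = 52.0 kJ mol⁻¹, ΔH2 = 20.0 kJ mol⁻¹)
    gas ⇌ partner, rate k3*(csat - [partner]) (k3 = 0.36 min⁻¹, csat = 5.8 mM)
    target ⇌ isomer of the product B (K4 = 2.5, k4 = 0.54 min⁻¹, Ea4 = 86.0 kJ mol⁻¹, ΔH4 = −46.0 kJ mol⁻¹)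
    partner → decomposed reagent (k5 = 0.041 min⁻¹, Ea5 = 89.0 kJ mol⁻¹)
    (constants at 50 °C)

- at the start none of partner is dissolved
- the list of constants is for 50 °C, to be carried to other temperatures by the activation energies and enthalpies

1. which of these there is most of at the end, counted by the substrate in it, summer (substrate / target / isomer of the product B / isomer of the product A)
2. which of these there is most of at the end, counted by the substrate in it, autumn (substrate / target / isomer of the product B / isomer of the product A)
3. final amount of the leader among these, as a percentage of the substrate charged, in summer
4. final amount of the leader among these, as a percentage of the substrate charged, in autumn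

Partner enters by transfer and is lost by decay. Once the reversible steps stand still, those two terms balance, and [partner] stands at the saturation level times a number I call the fill, 0.898 in summer: the transfer coefficient over the sum of transfer coefficient and decay constant, which is the fraction of saturation that partner keeps against its own decay. That puts summer partner at 5.21 mM. In autumn the decay constant rises to 0.283 min⁻¹, the fill falls to 0.560, and I put partner at 3.25 mM.

With [partner] held at that level and the reversible steps at balance, each form stands to substrate as its equilibrium constant times [partner], the constant for isomer of the product B being that of target times the equilibrium constant of the step from target. In summer that gave 2.50 for target, 6.25 for isomer of the product B and 2.60 for isomer of the product A. In autumn, with the constants carried by their enthalpies, it gave 0.669, 0.617 and 2.51. Those ratios promise isomer of the product B 50.6% in summer and isomer of the product A 52.3% in autumn.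

One number was not enough, since those shares carry no clock. At fixed [partner] the route to isomer of the product A is pseudo-first-order, and its relaxation time came to 82.2 min in summer, about the 80 min allowed, but 24.8 min in autumn, shorter than the run. So for summer I reckoned isomer of the product A at 13.1% and isomer of the product B, with its part of the remainder, at 55.7%. For autumn I reckoned isomer of the product A at 50.2%.

The forecast named the same leaders, isomer of the product B at 53% in summer and isomer of the product A at 47% in autumn, a little lower than my figures, noting that “the endothermic, faster route to A gains”.

The summer flask ended with isomer of the product B leading at 55.4%, and the autumn flask with isomer of the product A at 48.1%. Partner stood at 0.00520 M in summer and 0.00319 M in autumn after 80.0 min. Carried to a flask like autumn but kept at 85 °C, the fill drops to 0.256, which puts partner at 1.48 mM; that flask held 0.00146 M after 80.0 min.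

The numbers come from no measurement.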